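Remark on the chemistry: the target has no stereogenic centre (a mirror plane runs through C1 and C4 of the central ring), so the "single enantiomer" is the achiral compound itself and no enantioselective step is needed. Compound 5 is assumed to be a catalogue compound.

## Structural features

The target (C28H26O4) has a central benzene ring (ring A, C1–C6) that carries a 2-phenylethyl chain at C1, two 4-hydroxybenzyl groups at C2 and C6 (each joined through one CH2), hydroxyls at C3 and C5, and a single hydrogen at C4. The mirror plane through C1 and C4 makes the two 4-hydroxybenzyl arms and the two ring-A hydroxyls equivalent. The fragile parts are the electron-rich resorcinol ring and its two p-hydroxybenzyl (diarylmethane) units: strong acid can protonate ring A at an ipso carbon and expel a benzyl group as a quinone methide, and the polyphenol is prone to air oxidation in base. The real difficulty is the substitution pattern of ring A. Three carbon substituents sit side by side (C6, C1, C2), and the benzyl groups occupy the two most hindered activated positions, while the equally activated and more open C4 between the hydroxyls stays free. The feature the key step exploits is that ring A is a folded poly-β-carbonyl chain. C3–C4–C5 is a latent β-diketone, C2 and C6 are its two outer α-carbons (each already bearing an ArCH2 group), and C1 is a single carbon carrying the two-carbon chain. C2–C3–C4–C5–C6 with both arms is therefore a mirror-symmetric β-diketone, and one aldol bond (C1–C6) closes the ring with every substituent already in place.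

## Logic of the disconnections

Chain numbering of 7 used below: C1 = PhCH=, C2 = =CH, C3 = cinnamoyl C=O, C4 = branched CH, C5 and C7 = C=O, C6 = CH2 between them, C8 = CH2, C9 = ArCH2. On ring closure C3→C1, C4→C2, C5→C3, C6→C4, C7→C5, C8→C6 of ring A.

**12 ⇒ 9.** The two phenolic O–H bonds of the outer rings are traced back to O–CH2Ph bonds and the CH2–CH2 of the chain at C1 to an E C=C. The alkene is there because it leaves the C1 substituent without α-hydrogens at the stage of the key step. The benzyl ethers are there because they survive strong base and leave under the same conditions that saturate the alkene. Nothing is gained in skeleton, but the last step must do three things in one hydrogenation without acid.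

**9 ⇒ 7 (key).** The ring-A bond C1–C6 (C3–C8 of 7) is cut and one molecule of water is added back, which opens the pentasubstituted arene to an acyclic chain. The gain is large: the regiochemical problem of ring A disappears, because in 7 every substituent is fixed on a defined chain carbon, and the precursor needs no aromatic substitution chemistry at all. The forward step must form a C–C bond from C8 to C3 in preference to O-cyclisation, conjugate addition to the C1=C2 bond, and chain fragmentation.

**7 ⇒ 4 + 5.** The C3–C4 bond is cut. 4 is mirror-symmetric, so acylation at either outer α-carbon gives the same compound, and 5 delivers ring-A C1 together with the chain and the phenyl ring. The forward step needs acylation at the outer (γ) carbon of 4 rather than the central one, and 1,2- rather than 1,4-addition to 5.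

**4 ⇒ 1 + 2 (twice).** Both ArCH2–CH2 bonds (C1–C2 and C6–C7 of 4) are cut in a two-directional sense. This reduces 4 to a five-carbon symmetric core and two identical benzylic electrophiles. The forward step needs alkylation at each terminal carbon of 1 in turn, never at the central carbon or at oxygen.

## Other disconnections considered

**Alternative 1:** (the first that comes to mind, and the presumed biogenesis). Cut both ArCH2–C(ring A) bonds. Forward, a double Friedel–Crafts-type benzylation of dihydropinosylvin A1 with 4-hydroxybenzyl alcohol A2, through the p-quinone methide A3, would give 12 directly. The chosen plan is preferred because A1 offers three activated positions (C2, C6 and C4), and the target needs exactly the two more hindered ones with C4 untouched. Nothing in A1 distinguishes them, each benzylation makes the ring more nucleophilic, and A3 can also alkylate its own phenol ring. On mechanistic grounds a mixture of mono-, bis- and tris-benzylated regioisomers and oligomers is expected, so the short step count does not solve the selectivity problem.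

**Alternative 2:** Cut the same two bonds as cross-couplings. The dimethyl ether A4 would be dibrominated to A5, coupled twice with the benzylzinc reagent A6 (Negishi) to the tetramethyl ether A7, and demethylated to 12. Regiochemistry is moved to a halogenation, which is plausible. But each C–Br bond is flanked by OMe and the chain, and the second coupling also sits next to a new benzyl group. A4 must first be made, so the route is longer, and it ends with a fourfold Lewis-acid demethylation of an acid-sensitive diarylmethane. It is still arene functionalisation, whereas the chosen plan fixes the pattern by constructing the ring.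

**Alternative 3:** Build ring A at the cyclohexane-1,3-dione level. Michael addition of the benzylmalonate A9 to the enone A8, Claisen (Dieckmann-type) closure and decarboxylation would give the dione A10, and dehydrogenation would then give 10. The Michael step joins a tertiary malonate carbanion to an α,β-disubstituted enone and should be slow and reversible. Three stereocentres are made only to be destroyed, a separate oxidation is needed in the presence of benzyl ethers and benzylic CH2 groups, and A8 needs its own regiocontrolled synthesis. The chosen plan reaches the aromatic oxidation level directly and in fewer steps.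

Key step: step 3

## Steps

Step 1
Reactants: 1 pentane-2,4-dione; 2 4-(benzyloxy)benzyl chloride (2 equiv)
Product: 4 1,7-bis[4-(benzyloxy)phenyl]heptane-3,5-dione, via monoalkylated diketone 3 (not isolated)
Conditions: LDA (2.1 equiv), THF, 0 °C; 2 (1.0 equiv), 0 °C; LDA (1.1 equiv), 0 °C; 2 (1.0 equiv), 0 °C → rt; sat. aq. NH4Cl
Reagents that add atoms: none
Why: Two-directional γ-alkylation of a β-diketone 1,3-dianion: the terminal carbanion is far more nucleophilic than the central one, so 2 should react only at the methyl carbon to give 3; the third equivalent of base should regenerate a dianion at the remaining methyl group (more acidic and less hindered than the substituted methylene), so the second benzylation should go to the other terminus and give symmetric 4.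

Step 2
Reactants: 4 1,7-bis[4-(benzyloxy)phenyl]heptane-3,5-dione; 5 (E)-N-methoxy-N-methylcinnamamide
Product: 7 (E)-4-[4-(benzyloxy)benzyl]-9-[4-(benzyloxy)phenyl]-1-phenylnon-1-ene-3,5,7-trione, via tetrahedral N-methoxy-N-methyl adduct 6 (not isolated)
Conditions: LDA (2.2 equiv), THF, −78 → 0 °C; 5 (1.1 equiv), −78 → 0 °C; sat. aq. NH4Cl, 0 °C
Reagents that add atoms: none
Why: Claisen-type γ-acylation of the dianion of 4 with a Weinreb amide: the chelated adduct 6 should persist until work-up, which prevents proton transfer from product to unreacted dianion and favours 1,2- over 1,4-addition; the two termini of 4 are equivalent, so only one constitution can form, and the mildly acidic quench avoids acid-catalysed pyranone closure of 7.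

Step 3
Reactants: 7 (E)-4-[4-(benzyloxy)benzyl]-9-[4-(benzyloxy)phenyl]-1-phenylnon-1-ene-3,5,7-trione
Product: 9 4,6-bis[4-(benzyloxy)benzyl]-5-[(E)-2-phenylethenyl]benzene-1,3-diol, via cyclic aldol adduct 8 (not isolated)
Conditions: KOH (2 M aq., 5 equiv), MeOH–THF (degassed), Ar, rt → 50 °C; then 1 M HCl to pH 3, 0 °C
Reagents that add atoms: none
Why: Intramolecular aldol cyclodehydration of an acyclic 1,3,5-triketone to a resorcinol, the laboratory counterpart of the stilbene-synthase-type closure of cinnamoyl polyketides; the closest known reaction type is the cyclisation of 2,4,6-triketones to orcinol-type resorcinols in aqueous alkali. Hydroxide should first give the C5–C7 diketonate (C6–H is the most acidic proton), and reversible γ-deprotonation at C8 then gives a dienolate whose C8 adds to the C3 carbonyl, which stays largely ketonic because the C4 benzyl substituent disfavours enolisation across C3–C5. The only ring closed is ring A (future C1–C6 bond), in a six-membered 6-(enolendo)-exo-trig mode, giving 8. β-Elimination of water from 8 and tautomerisation of the cyclohexenedione to the diphenol make the sequence irreversible, so reversible diversions (retro-aldol, oxa- or carba-Michael addition of the diketonate to the styryl ketone) can drain back toward 9. No stereocentre survives: C4 of 7 and the three sp3 centres of 8 all become aromatic carbons, and the E alkene is untouched. The step needs regioselectivity (which α-carbon attacks which carbonyl) and chemoselectivity (C-aldol versus O-cyclisation to a 4-pyranone); the first is secured because the cinnamoyl terminus has no α-hydrogen, leaving C8→C3 as the only six-membered carbocyclic aldol, and the second because pyranone formation is acid-promoted whereas base holds the oxygens as enolates. A potassium counter-ion in a protic medium is chosen because closure needs the C5–C7 diketonate in its open, non-chelated form with C4 and C8 on the same side. The product carries both benzyl arms, the styryl group and the 1,3-diol in the target's pattern by construction, so aromatic substitution regiochemistry never arises.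

Step 4
Reactants: 9 4,6-bis[4-(benzyloxy)benzyl]-5-[(E)-2-phenylethenyl]benzene-1,3-diol
Product: 12 4,6-bis(4-hydroxybenzyl)-5-(2-phenylethyl)benzene-1,3-diol, via bibenzyl bis(benzyl ether) 10 (not isolated), via mono(benzyl ether) 11 (not isolated)
Conditions: H2 (1 atm), 10% Pd/C, EtOAc–MeOH, rt
Reagents that add atoms: none
Why: Heterogeneous catalytic hydrogenation should saturate the stilbene C=C first (10) and then hydrogenolyse both aryl benzyl ethers (11, then 12) in the same flask; the free phenols, the diarylmethane C–C bonds and the aromatic rings are inert under these neutral conditions, so the acid-sensitive target is released without acid.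

## Compound list

1 | pentane-2,4-dione | CC(=O)CC(C)=O | starting material
2 | 4-(benzyloxy)benzyl chloride | ClCc1ccc(OCc2ccccc2)cc1 | starting material
3 | 6-[4-(benzyloxy)phenyl]hexane-2,4-dione (formed in the flask, not isolated) | CC(=O)CC(=O)CCc1ccc(OCc2ccccc2)cc1 | intermediate
4 | 1,7-bis[4-(benzyloxy)phenyl]heptane-3,5-dione | O=C(CCc1ccc(OCc2ccccc2)cc1)CC(=O)CCc1ccc(OCc2ccccc2)cc1 | intermediate
5 | (E)-N-methoxy-N-methylcinnamamide | CON(C)C(=O)/C=C/c1ccccc1 | starting material
6 | (E)-4-[4-(benzyloxy)benzyl]-9-[4-(benzyloxy)phenyl]-3-hydroxy-3-[methoxy(methyl)amino]-1-phenylnon-1-ene-5,7-dione (lithium chelate in the flask, drawn neutral; stereoisomer mixture; not isolated) | CON(C)C(O)(/C=C/c1ccccc1)C(Cc1ccc(OCc2ccccc2)cc1)C(=O)CC(=O)CCc1ccc(OCc2ccccc2)cc1 | intermediate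
7 | (E)-4-[4-(benzyloxy)benzyl]-9-[4-(benzyloxy)phenyl]-1-phenylnon-1-ene-3,5,7-trione (racemic at C4, enol tautomers) | O=C(/C=C/c1ccccc1)C(Cc1ccc(OCc2ccccc2)cc1)C(=O)CC(=O)CCc1ccc(OCc2ccccc2)cc1 | intermediate
8 | 4,6-bis[4-(benzyloxy)benzyl]-5-hydroxy-5-[(E)-2-phenylethenyl]cyclohexane-1,3-dione (stereoisomer mixture; not isolated) | O=C1CC(=O)C(Cc2ccc(OCc3ccccc3)cc2)C(O)(/C=C/c2ccccc2)C1Cc4ccc(OCc5ccccc5)cc4 | intermediate
9 | 4,6-bis[4-(benzyloxy)benzyl]-5-[(E)-2-phenylethenyl]benzene-1,3-diol | Oc1cc(O)c(Cc2ccc(OCc3ccccc3)cc2)c(/C=C/c2ccccc2)c1Cc4ccc(OCc5ccccc5)cc4 | intermediate
10 | 4,6-bis[4-(benzyloxy)benzyl]-5-(2-phenylethyl)benzene-1,3-diol (not isolated) | Oc1cc(O)c(Cc2ccc(OCc3ccccc3)cc2)c(CCc2ccccc2)c1Cc4ccc(OCc5ccccc5)cc4 | intermediate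
11 | 4-[4-(benzyloxy)benzyl]-6-(4-hydroxybenzyl)-5-(2-phenylethyl)benzene-1,3-diol (not isolated) | Oc1cc(O)c(Cc2ccc(OCc3ccccc3)cc2)c(CCc2ccccc2)c1Cc4ccc(O)cc4 | intermediate
12 | 4,6-bis(4-hydroxybenzyl)-5-(2-phenylethyl)benzene-1,3-diol (CNP0361781.0) | Oc1ccc(Cc2c(O)cc(O)c(Cc3ccc(O)cc3)c2CCc2ccccc2)cc1 | target

## Step count and least certain steps

Total step count: 4. Longest linear sequence: 4 steps (1 → 4 → 7 → 9 → 12).

**Step 3 (key step).** The most likely failure is diversion of the major anion before the slower γ-deprotonation and aldol can occur. The C5–C7 diketonate can add through carbon (C6) or oxygen to the styryl ketone in a six-membered conjugate addition, and hydroxide can cleave the α-branched diketone by retro-Claisen fragmentation. Both consume 7 without closing ring A, and the conjugate adducts may revert only slowly. Fallback: set out from 4 and acylate its dianion with N-methoxy-N-methyl-3-phenylpropanamide under the conditions of step 2. This should give the saturated triketone 4-[4-(benzyloxy)benzyl]-9-[4-(benzyloxy)phenyl]-1-phenylnonane-3,5,7-trione F1, which has no Michael acceptor. The same alkaline aldol cyclodehydration should then give 10, where the route is rejoined inside step 4 (hydrogenolysis only). The price is that the saturated acyl terminus is enolisable, so a second aldol mode becomes possible and its isomeric product would have to be separated.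

**Step 2.** The most likely failure is sluggish acylation: the γ-carbanion of 4 is secondary and hindered, so conjugate addition to the cinnamoyl unit or simple recovery of 4 may compete. Fallback: set out from 4 and add its dianion to (E)-cinnamaldehyde, a faster and strictly 1,2-selective aldol addition. This should give the allylic alcohol (E)-4-[4-(benzyloxy)benzyl]-9-[4-(benzyloxy)phenyl]-3-hydroxy-1-phenylnon-1-ene-5,7-dione F2. Oxidation of the allylic alcohol (MnO2 or Dess–Martin periodinane, CH2Cl2) should then give 7.

**Step 1.** The most likely failure is incomplete control of the one-pot double alkylation: partial second dianion formation, a second benzylation at the already substituted methylene, or some central C- or O-alkylation would give mixtures that are tedious to separate. Fallback: set out from 1 and use a two-directional aldol condensation instead of alkylation. The boron chelate of 1 (B2O3, B(OBu)3, n-BuNH2, EtOAc, then dilute HCl) is condensed with two equivalents of 4-(benzyloxy)benzaldehyde at both methyl groups. This should give (1E,6E)-1,7-bis[4-(benzyloxy)phenyl]hepta-1,6-diene-3,5-dione F3. Chemoselective hydrogenation of the two C=C bonds with retention of the benzyl ethers (H2, Pd/C poisoned with Ph2S, or RhCl(PPh3)3) should then give 4.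

## Further compounds

F1 | step 3 | 4-[4-(benzyloxy)benzyl]-9-[4-(benzyloxy)phenyl]-1-phenylnonane-3,5,7-trione | O=C(CCc1ccccc1)C(Cc1ccc(OCc2ccccc2)cc1)C(=O)CC(=O)CCc1ccc(OCc2ccccc2)cc1
F2 | step 2 | (E)-4-[4-(benzyloxy)benzyl]-9-[4-(benzyloxy)phenyl]-3-hydroxy-1-phenylnon-1-ene-5,7-dione (stereoisomer mixture) | OC(/C=C/c1ccccc1)C(Cc1ccc(OCc2ccccc2)cc1)C(=O)CC(=O)CCc1ccc(OCc2ccccc2)cc1
F3 | step 1 | (1E,6E)-1,7-bis[4-(benzyloxy)phenyl]hepta-1,6-diene-3,5-dione | O=C(/C=C/c1ccc(OCc2ccccc2)cc1)CC(=O)/C=C/c1ccc(OCc2ccccc2)cc1
A1 | alternative 1 | 5-(2-phenylethyl)benzene-1,3-diol (dihydropinosylvin) | Oc1cc(O)cc(CCc2ccccc2)c1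
A2 | alternative 1 | 4-(hydroxymethyl)phenol (4-hydroxybenzyl alcohol) | OCc1ccc(O)cc1
A3 | alternative 1 | 4-methylidenecyclohexa-2,5-dien-1-one (p-quinone methide) | C=C1C=CC(=O)C=C1
A4 | alternative 2 | 1,5-dimethoxy-3-(2-phenylethyl)benzene | COc1cc(OC)cc(CCc2ccccc2)c1
A5 | alternative 2 | 2,4-dibromo-1,5-dimethoxy-3-(2-phenylethyl)benzene | COc1cc(OC)c(Br)c(CCc2ccccc2)c1Br
A6 | alternative 2 | (4-methoxybenzyl)zinc chloride | COc1ccc(C[Zn]Cl)cc1
A7 | alternative 2 | 1,5-dimethoxy-2,4-bis(4-methoxybenzyl)-3-(2-phenylethyl)benzene | COc1ccc(Cc2c(OC)cc(OC)c(Cc3ccc(OC)cc3)c2CCc2ccccc2)cc1
A8 | alternative 3 | (E)-3-[4-(benzyloxy)benzyl]-6-phenylhex-3-en-2-one | CC(=O)/C(Cc1ccc(OCc2ccccc2)cc1)=C/CCc1ccccc1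
A9 | alternative 3 | diethyl 2-[4-(benzyloxy)benzyl]propanedioate | CCOC(=O)C(Cc1ccc(OCc2ccccc2)cc1)C(=O)OCC
A10 | alternative 3 | 4,6-bis[4-(benzyloxy)benzyl]-5-(2-phenylethyl)cyclohexane-1,3-dione (stereoisomer mixture) | O=C1CC(=O)C(Cc2ccc(OCc3ccccc3)cc2)C(CCc2ccccc2)C1Cc4ccc(OCc5ccccc5)cc4
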